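Take the closed ochre vessel and follow it to 8.0 d.

| flask | L | G | temperature | remark | time |
|---|---|---|---|---|---|
| ochre | 0.034 M | 1.7 mM | 35 °C | the very flask that is asked about, followed so far |  |
| grey | 0.034 M | 3.4 mM | 30 °C | run made earlier |  |
| flask | 0.034 M | 1.7 mM | 35 °C |  | 8.0 d |

| run | time / d | X / % | L / % |
|---|---|---|---|
| ochre | 0.417 | 9.9 | 89.8 |
| ochre | 0.833 | 27.6 | 73.4 |
| ochre | 1.25 | 41.0 | 53.0 |
| ochre | 2.50 | 64.7 | 22.7 |
| ochre | 5.00 | 59.4 | 3.8 |
| grey | 0.625 | 22.4 | 79.0 |
| grey | 1.25 | 50.7 | 50.1 |
| grey | 2.50 | 74.8 | 14.8 |
| grey | 4.00 | 78.3 | 5.4 |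
| grey | 8.00 | 60.8 | 0.8 |

(readings scatter by 1 percentage point)

- beta: change nothing and wait 8.0 d more
- alpha: at 8.0 d take out 90% of the X then present, then wait 8.0 d
- epsilon: at 8.0 d raise the temperature by 25 K, then wait 8.0 d
- zeta: at 8.0 d add G, 100% of the amount charged, then wait 8.0 d

- X, in percent of the L first charged, at 8.0 d
- the option that brings most further X ("none" if no option brings more than 2 percentage points) (beta / alpha / epsilon / zeta / none)
- X present, with what was taken out counted in, in percent of the L first charged, after beta
- X present, with what was taken out counted in, in percent of the L first charged, after epsilon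

- what is taken out of X is counted as made
- what may be going on: L + J -> X + J; L + G -> J + X; X -> D
- additions bring no volume worth counting

1. Read the loss of L on the last two ochre readings, where it runs pseudo-first-order: k_L = 0.715 /d.

2. Read the loss of X over the same interval. Take D as what L and X no longer hold, and divide its gain by the time and the mean X: k_D = 0.156 /d.

3. Form S = k_L/k_D, the number of times faster L goes into X than X goes into D: S = 4.58. L therefore fades faster than X, and the late flask is plain decay of X.

4. Run both losses forward from the last ochre reading. L falls to 0.445% at 8.0 d, against the margin of 2 percentage points, and X stands at 39.7%.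

5. Read the options. Beta leaves 11.4%. Alpha banks 36.8%, still below X at 8.0 d. Zeta has L at 0.445% to work on. The cooler grey run reads k_D = 0.0794 /d, so ochre's is twice that. Expect epsilon to leave X near zero. Answer: none.

6. Test whether one number is enough, reckoning from the charge with S and without a reading: X = 36.3%, below step 4. The early readings show a lag, which S does not hold.

The forecast puts X higher, 42% now and 14% after beta , with best none and 0% after epsilon, and on zeta it says “Adding G cannot help, since almost no L remains”.

The flask gives 40.1%, best none, 12.4% after beta and 0% after epsilon.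

    L + J → X + J, rate k1*[J]*[L] (k = 21.5 /M/h, Ea = 52.0 kJ/mol)
    L + G → J + X (k = 1.80 /M/h, Ea = 55.0 kJ/mol)
    X → D (k = 0.00615 /h, Ea = 107 kJ/mol)
    (constants at 35 °C)

Hold S against this flask: the reckoning from the charge lies 3.8 points under its X. Now take the neighbour flask, charged with 6.8 × 10⁻⁴ M of G. At 8.00 d it holds 6.74 × 10⁻⁴ M of J against 0.00156 M here, so scale S by that ratio of J, which gives 1.98. Reckoned from the charge, the neighbour keeps 8.45% of L, and it holds 7.9%. The same reckoning gives the neighbour 40.9% of X, and it holds 44.9%, again 4.0 points above.

All runs come from a simulation with constants of no real substance, noise included.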